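**Plan**

1. Retrosynthetic cuts, in order: the C18–O angelate ester; C12–C13 (a C12 Grignard reagent onto the β-carbon of (S)-β-butyrolactone); C8–C9 of ring B together with the O8–C12 lactone bond (SmI2 ketyl–enoate closure); C9=C11 (Horner–Wadsworth–Emmons). What remains is a cyclohexane ring A carrying C18, the C6–C8 chain and C9.
2. Enabling feature: in the seco compound C8 (ketone carbon) and C9 (enoate β-carbon on quaternary C10) are both electrophilic and lie 1,6 to each other across C7–C6–C5–C10, so ring B can be closed reductively through a C8 ketyl. Ring A is close to mirror-symmetric through C2 and C5 (C4: axial CH3, equatorial C18H2O; C10: axial CH3, equatorial C9).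
3. Because of that near-symmetry, natural dehydroabietic acid supplies ring A of this ent-labdane when its C4 and C10 swap roles: its carboxyl carbon becomes C9, its aromatic C9 becomes C18, and its C6–C7–C8 keep their places.
4. Forward order: ring A is cut out of the resin acid by arene degradation; C18, C8 and C9 are differentiated; ring B and a transient γ-lactone form in one SmI2 step; the lactone is reduced; the C13–C15 unit is joined at C12; the angelate goes on last.
5. Stereochemistry: C4, C5 and C10 come unchanged from dehydroabietic acid; C8 and C9 from the chair-like radical closure; C13 from (S)-β-butyrolactone by SN2 inversion; the Z alkene from angelic acid.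

Key step: step 11

Remark: positions carry the numbering of the target ent-labdane throughout, also in the monocyclic intermediates (C18 = oxygenated CH2 on C4, C19 and C20 = methyls on C4 and C10, C17 = methyl on C8); dehydroabietic acid and (S)-β-butyrolactone are taken as commercial single enantiomers.

**Route**

Step 1
Reactants: 1 dehydroabietic acid
Product: 2 methyl dehydroabietate
Conditions: MeI, K2CO3, DMF, rt
Reagents that add atoms: iodomethane, CI
Why: O-alkylation of the potassium carboxylate (SN2 esterification) is insensitive to the steric hindrance that blocks Fischer esterification of this tertiary acid and installs the ester that later marks C9.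

Step 2
Reactants: 2 methyl dehydroabietate
Product: 3 ring A diacid monoester (C18 acid; C8 acid; C9 methyl ester)
Conditions: RuCl3·xH2O (5 mol %), NaIO4 (excess), CCl4–MeCN–H2O, rt
Reagents that add atoms: sodium periodate, [Na+].[O-]I(=O)(=O)=O; water, O
Why: RuO4 generated catalytically from RuCl3 and NaIO4 degrades alkyl-substituted benzene rings down to carboxyl groups at their points of attachment (oxidative arene degradation), so the two ring-fusion arene carbons of 2 should emerge as the C8 and C18 acids while saturated ring A, its three stereocentres and the ester stay intact.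

Step 3
Reactants: 3 ring A diacid monoester
Product: 4 C18 acid dimethyl ester (C8 and C9 methyl esters)
Conditions: MeOH, H2SO4 (cat.), rt
Reagents that add atoms: methanol, CO
Why: Fischer esterification discriminates on steric grounds, so the primary C8 acid should esterify at room temperature while the C18 acid on quaternary C4 stays free, and any triester formed by over-reaction is achiral and leaves in the neutral wash, so it cannot erode enantiopurity.

Step 4
Reactants: 4 C18 acid dimethyl ester
Product: 5 C18 alcohol dimethyl ester
Conditions: BH3·SMe2, THF, 0 °C → rt; aqueous work-up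
Reagents that add atoms: none
Why: Borane reduces carboxylic acids through acyloxyboranes far faster than it reduces esters (chemoselective borane reduction), so only C18 should be taken to the alcohol.

Step 5
Reactants: 5 C18 alcohol dimethyl ester
Product: 6 C18 silyl ether dimethyl ester
Conditions: TBSCl, imidazole, DMF, rt
Reagents that add atoms: tert-butyldimethylsilyl chloride, CC(C)(C)[Si](C)(C)Cl
Why: Imidazole-promoted silylation of the neopentyl primary alcohol is routine and locks in the difference between C18 and C9 on which the absolute configuration of ring A now rests, while also preventing bridging lactonisation of the C18 hydroxyl onto the cis-1,3 C9 ester.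

Step 6
Reactants: 6 C18 silyl ether dimethyl ester
Product: 7 C8 Weinreb amide
Conditions: MeNH(OMe)·HCl, i-PrMgCl, THF, −20 → 0 °C
Reagents that add atoms: N,O-dimethylhydroxylamine hydrochloride, CNOC.Cl
Why: The chloromagnesium amide of N,O-dimethylhydroxylamine converts unhindered esters directly into Weinreb amides at low temperature (ester aminolysis), whereas the C9 ester on quaternary C10 is too hindered to react.

Step 7
Reactants: 7 C8 Weinreb amide
Product: 8 C8 methyl ketone
Conditions: MeMgBr, THF, 0 °C
Reagents that add atoms: methylmagnesium bromide, C[Mg]Br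
Why: Grignard addition to a Weinreb amide stops at the chelated tetrahedral intermediate, which releases the methyl ketone (C8 with C17) only on work-up, and the hindered C9 ester is inert at this temperature.

Step 8
Reactants: 8 C8 methyl ketone
Product: 9 C8/C9 diol (both C8 epimers)
Conditions: LiAlH4, THF, 0 °C → rt
Reagents that add atoms: none
Why: LiAlH4 reduces the hindered C9 ester to the neopentyl alcohol and at the same time the ketone to a secondary alcohol whose configuration is irrelevant because the next step removes it, the silyl ether being stable to hydride.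

Step 9
Reactants: 9 C8/C9 diol
Product: 10 keto aldehyde
Conditions: n-Pr4N[RuO4] (5 mol %), NMO, 4 Å MS, CH2Cl2, rt
Reagents that add atoms: none
Why: Ley–Griffith oxidation takes the primary and the secondary alcohol to aldehyde and ketone under neutral conditions, so the non-enolisable C9 aldehyde and the C8 methyl ketone are set up together without aldol chemistry.

Step 10
Reactants: 10 keto aldehyde; 11 triethyl phosphonoacetate
Product: 12 ring A keto-enoate
Conditions: 11 (1.2 equiv), NaH (1.1 equiv), THF, 0 °C → rt
Reagents that add atoms: none
Why: The Horner–Wadsworth–Emmons anion reacts much faster with an aldehyde than with a methyl ketone and gives the E-enoate, and keeping the phosphonate in slight excess over NaH leaves no free base to enolise the ketone.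

Step 11
Reactants: 12 ring A keto-enoate
Product: 14 C18-silyloxy ent-sclareolide-type lactone, via samarium alkoxide ester 13 (not isolated)
Conditions: SmI2 (2.5 equiv), t-BuOH (2 equiv), THF, −78 °C → rt
Reagents that add atoms: samarium diiodide, I[Sm]I (held only in intermediate 13)
Why: Electron transfer from divalent samarium to the C8 ketone gives a ketyl radical that adds to C9, the β-carbon of the enoate on quaternary C10, after which a second SmI2 reduces the C11 radical to a samarium enolate that t-BuOH protonates, and the trivalent samarium alkoxide 13 attacks the C12 ester carbonyl and expels ethoxide. The closest known reaction type is the SmI2 ketyl–olefin reductive cyclisation onto an α,β-unsaturated ester followed by lactonisation in the same flask. Ring B closes in the 6-exo-trig mode (C8 radical onto C9=C11) and the γ-lactone in the 5-exo-trig mode (O8 onto the C12 carbonyl). C9 is controlled by the chair transition state that the equatorial C5 and C10 tethers of ring A enforce, with the enoate arm equatorial and H-9 axial anti to the C10 methyl, and C8 is controlled by the preference of the bulky solvated O–Sm group for the equatorial position anti to the enoate, which places the C8 methyl axial. The step needs facial selectivity at the ketyl carbon and cyclisation that outruns simple reduction of either π system, and the substrate secures the first through the axial C10 methyl, which penalises an axial O–Sm group more than an axial methyl, and the second through the 1,6 spacing of C8 and C9 and the electron-poor acceptor. Only the ring A chair with both arms equatorial can cyclise, so ring inversion of 12 drains through that conformer.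

Step 12
Reactants: 14 C18-silyloxy ent-sclareolide-type lactone
Product: 15 8,12-diol
Conditions: LiAlH4, THF, 0 °C
Reagents that add atoms: none
Why: Hydride reduction of the γ-lactone gives the tertiary C8 alcohol and the primary C12 alcohol without touching any stereocentre.

Step 13
Reactants: 15 8,12-diol
Product: 16 bis(triethylsilyl) ether
Conditions: TESOTf (3 equiv), 2,6-lutidine, CH2Cl2, −78 → 0 °C
Reagents that add atoms: triethylsilyl trifluoromethanesulfonate, CC[Si](CC)(CC)OS(=O)(=O)C(F)(F)F
Why: The silyl triflate silylates even the tertiary C8 hydroxyl, which must be masked because a free C8–OH would close the 8,12-ether as soon as C12 carries a leaving group.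

Step 14
Reactants: 16 bis(triethylsilyl) ether
Product: 17 C12 alcohol with C8 triethylsilyl ether
Conditions: PPTS (cat.), MeOH–CH2Cl2, 0 °C
Reagents that add atoms: none
Why: Acid-catalysed methanolysis cleaves a primary triethylsilyl ether much faster than a tertiary one or a neopentyl tert-butyldimethylsilyl ether (sterically selective desilylation), so only the C12 hydroxyl should be freed.

Step 15
Reactants: 17 C12 alcohol with C8 triethylsilyl ether
Product: 18 C12 bromide
Conditions: CBr4, PPh3, CH2Cl2, 0 °C
Reagents that add atoms: tetrabromomethane, BrC(Br)(Br)Br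
Why: Appel bromination converts the primary alcohol into the bromide by SN2 displacement of the alkoxyphosphonium ion under neutral conditions that spare both silyl ethers.

Step 16
Reactants: 18 C12 bromide; 19 (S)-β-butyrolactone
Product: 21 bis-silylated C15 acid, via C12 Grignard reagent 20 (not isolated)
Conditions: Mg, THF, 40 °C; then CuI (10 mol %), 19, THF–Me2S, −30 → 0 °C; cold dilute HCl work-up
Reagents that add atoms: magnesium, [Mg] (held only in intermediate 20)
Why: Copper-catalysed Grignard reagents open β-lactones by SN2 attack at the β-carbon (alkyl–oxygen cleavage) with inversion, so the S lactone should deliver C13 in the S configuration of the target together with the free C15 acid in one operation.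

Step 17
Reactants: 21 bis-silylated C15 acid
Product: 22 allyl ester
Conditions: allyl bromide, K2CO3, DMF, rt
Reagents that add atoms: allyl bromide, C=CCBr
Why: Carboxylate alkylation gives the allyl ester, which keeps C15 out of the coming acylation and can be removed later under neutral conditions that an angelate tolerates.

Step 18
Reactants: 22 allyl ester
Product: 23 C8,C18-diol allyl ester
Conditions: HF·pyridine, pyridine, THF, 0 °C → rt
Reagents that add atoms: none
Why: Buffered hydrogen fluoride cleaves both silyl ethers (fluoride-driven desilylation) without hydrolysing the allyl ester or dehydrating the tertiary alcohol.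

Step 19
Reactants: 23 C8,C18-diol allyl ester; 24 angelic acid
Product: 26 C18 angelate allyl ester, via angelic mixed anhydride 25 (not isolated)
Conditions: 24, 2,4,6-trichlorobenzoyl chloride, Et3N, toluene, rt; then 23, toluene, 80 °C
Reagents that add atoms: 2,4,6-trichlorobenzoyl chloride, O=C(Cl)c1c(Cl)cc(Cl)cc1Cl (held only in intermediate 25)
Why: Yamaguchi esterification through the mixed anhydride acylates the primary C18 hydroxyl, leaves the tertiary C8 hydroxyl untouched and, run without a nucleophilic amine catalyst, should keep the Z geometry of the angelate.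

Step 20
Reactants: 26 C18 angelate allyl ester
Product: 27 CNP0315745.1
Conditions: Pd(PPh3)4 (5 mol %), morpholine, THF, rt
Reagents that add atoms: none
Why: Zerovalent palladium ionises the allyl ester to a π-allyl complex that morpholine intercepts (Tsuji–Trost deallylation), which frees the C15 acid without acid or base that could isomerise or cleave the angelate.

**Compound list**

1 | dehydroabietic acid (natural abieta-8,11,13-trien-18-oic acid) | CC(C)C1=CC2=C(C=C1)[C@]3(CCC[C@@]([C@@H]3CC2)(C)C(=O)O)C | starting material
2 | methyl dehydroabietate | CC(C)C1=CC2=C(C=C1)[C@]3(CCC[C@@]([C@@H]3CC2)(C)C(=O)OC)C | intermediate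
3 | ring A diacid monoester: cyclohexane C1–C5/C10 with C4 (CH3, C18O2H), C5 (H, CH2CH2–C8O2H) and C10 (CH3, C9O2Me); C4 methyl, C5 chain and C10 methyl all cis, C18 and C9 on the other face (both methyls axial, the three carbon arms equatorial) | OC(=O)[C@@]1(C)CCC[C@](C(=O)OC)(C)[C@@H]1CCC(=O)O | intermediate
4 | as 3 with the C8 acid as methyl ester (C18 acid, C8 and C9 methyl esters) | OC(=O)[C@@]1(C)CCC[C@](C(=O)OC)(C)[C@@H]1CCC(=O)OC | intermediate
5 | as 4 with C18 as CH2OH | OC[C@@]1(C)CCC[C@](C(=O)OC)(C)[C@@H]1CCC(=O)OC | intermediate
6 | as 5 with C18 as CH2OTBS | CC(C)(C)[Si](C)(C)OC[C@@]1(C)CCC[C@](C(=O)OC)(C)[C@@H]1CCC(=O)OC | intermediate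
7 | as 6 with C8 as N-methoxy-N-methylamide | CC(C)(C)[Si](C)(C)OC[C@@]1(C)CCC[C@](C(=O)OC)(C)[C@@H]1CCC(=O)N(C)OC | intermediate
8 | as 6 with C8 as methyl ketone (C17 added), C9 still methyl ester | CC(C)(C)[Si](C)(C)OC[C@@]1(C)CCC[C@](C(=O)OC)(C)[C@@H]1CCC(C)=O | intermediate
9 | diol: C9 as CH2OH, C8 as CH(OH)CH3 (both C8 epimers), C18 as CH2OTBS | CC(C)(C)[Si](C)(C)OC[C@@]1(C)CCC[C@](CO)(C)[C@@H]1CCC(C)O | intermediate
10 | keto aldehyde: C9 as CHO on C10, C8 methyl ketone, C18 as CH2OTBS | CC(C)(C)[Si](C)(C)OC[C@@]1(C)CCC[C@](C=O)(C)[C@@H]1CCC(C)=O | intermediate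
11 | triethyl phosphonoacetate | CCOC(=O)CP(=O)(OCC)OCC | starting material
12 | ring A keto-enoate: ethyl (E)-enoate C9=C11–C12 on C10, C8 methyl ketone on the C5 chain, C18 as CH2OTBS; ring A configuration as in 3 | CC(C)(C)[Si](C)(C)OC[C@@]1(C)CCC[C@](/C=C/C(=O)OCC)(C)[C@@H]1CCC(C)=O | intermediate
13 | diiodosamarium alkoxide of the ring-closed 8-hydroxy ethyl ester: trans-decalin, O8 equatorial and trans to the equatorial C11 arm, C17 axial on the face of C20 | CC(C)(C)[Si](C)(C)OC[C@@]1(C)CCC[C@]2(C)[C@@H]1CC[C@](C)(O[Sm](I)I)[C@H]2CC(=O)OCC | intermediate (not isolated)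
14 | C18-(tert-butyldimethylsilyloxy) ent-sclareolide-type 8,12-lactone: trans-decalin with C19, C20, C17 and C11 on one face and H-5, H-9, C18 and O8 on the other; γ-lactone trans-fused at C8/C9 | CC(C)(C)[Si](C)(C)OC[C@@]1(C)CCC[C@]2(C)[C@@H]1CC[C@]3(C)OC(=O)C[C@@H]23 | intermediate
15 | 8,12-diol (tertiary equatorial 8-OH, primary 12-OH), C18 as CH2OTBS; ring configuration as in 14 | CC(C)(C)[Si](C)(C)OC[C@@]1(C)CCC[C@]2(C)[C@@H]1CC[C@](C)(O)[C@H]2CCO | intermediate
16 | 8,12-bis(triethylsilyl) ether of 15 | CC(C)(C)[Si](C)(C)OC[C@@]1(C)CCC[C@]2(C)[C@@H]1CC[C@](C)(O[Si](CC)(CC)CC)[C@H]2CCO[Si](CC)(CC)CC | intermediate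
17 | 8-triethylsilyl ether with free 12-OH | CC(C)(C)[Si](C)(C)OC[C@@]1(C)CCC[C@]2(C)[C@@H]1CC[C@](C)(O[Si](CC)(CC)CC)[C@H]2CCO | intermediate
18 | C12 bromide (8-OTES, 18-OTBS) | CC(C)(C)[Si](C)(C)OC[C@@]1(C)CCC[C@]2(C)[C@@H]1CC[C@](C)(O[Si](CC)(CC)CC)[C@H]2CCBr | intermediate
19 | (S)-β-butyrolactone ((S)-4-methyloxetan-2-one) | C[C@H]1CC(=O)O1 | starting material
20 | C12 Grignard reagent from 18 | CC(C)(C)[Si](C)(C)OC[C@@]1(C)CCC[C@]2(C)[C@@H]1CC[C@](C)(O[Si](CC)(CC)CC)[C@H]2CC[Mg]Br | intermediate (not isolated)
21 | (13S)-15-oic acid with 8-OTES and 18-OTBS (full ent-labdane skeleton) | CC(C)(C)[Si](C)(C)OC[C@@]1(C)CCC[C@]2(C)[C@@H]1CC[C@](C)(O[Si](CC)(CC)CC)[C@H]2CC[C@H](C)CC(=O)O | intermediate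
22 | allyl ester of 21 | CC(C)(C)[Si](C)(C)OC[C@@]1(C)CCC[C@]2(C)[C@@H]1CC[C@](C)(O[Si](CC)(CC)CC)[C@H]2CC[C@H](C)CC(=O)OCC=C | intermediate
23 | allyl (13S)-8,18-dihydroxy-ent-labdan-15-oate (8-OH equatorial tertiary, 18-OH primary) | OC[C@@]1(C)CCC[C@]2(C)[C@@H]1CC[C@](C)(O)[C@H]2CC[C@H](C)CC(=O)OCC=C | intermediate
24 | angelic acid ((Z)-2-methylbut-2-enoic acid) | C/C=C(/C)C(=O)O | starting material
25 | angelic 2,4,6-trichlorobenzoic mixed anhydride | C/C=C(/C)C(=O)OC(=O)c1c(Cl)cc(Cl)cc1Cl | intermediate (not isolated)
26 | allyl ester of the target (18-O-angelate, free 8-OH) | C/C=C(/C)C(=O)OC[C@@]1(C)CCC[C@]2(C)[C@@H]1CC[C@](C)(O)[C@H]2CC[C@H](C)CC(=O)OCC=C | intermediate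
27 | CNP0315745.1: (13S)-18-angeloyloxy-8-hydroxy-ent-labdan-15-oic acid; trans-decalin with C19, C20, C17 and the C9 side chain on one face and H-5, H-9, C18 and 8-OH on the other | C/C=C(/C)C(=O)OC[C@@]1(C)CCC[C@]2(C)[C@@H]1CC[C@](C)(O)[C@H]2CC[C@H](C)CC(=O)O | target

**Count**

Total step count: 20. Longest linear sequence: 20 steps (1 to 27); 11, 19 and 24 are bought and enter directly.

**Steps most likely to fail**

Step 2. Oxidation at benzylic C7 may run alongside or ahead of cleavage of the only moderately electron-rich arene, which would shorten the C6–C8 chain or stall at ring-opened keto acids. The fallback activates the ring before cleaving it and switches to an oxidant that does not attack benzylic C–H. It sets out from 2: Friedel–Crafts acetylation (AcCl, AlCl3, CH2Cl2) should give methyl 12-acetyldehydroabietate F1, Baeyer–Villiger oxidation (mCPBA, CH2Cl2) methyl 12-acetoxydehydroabietate F2, and methanolysis (K2CO3, MeOH) the phenol methyl 12-hydroxydehydroabietate F3. Ozonolysis of the phenol ring (O3, AcOH–CH2Cl2, then H2O2) should then degrade it to the same diacid, and the route is rejoined at 3.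

Step 11. The ketyl may add through the alternative chair with the O–Sm group axial (poor facial selectivity at C8), or be reduced and protonated before ring closure. The fallback still forms C8–C9 but sets C8 afterwards by reagent approach anti to the axial C10 methyl. It sets out from 12: kinetic enolisation at C17 and triflation (LiN(i-Pr)2, THF, −78 °C, then PhNTf2) should give the terminal enol triflate F4. An intramolecular reductive Heck reaction (Pd(OAc)2, PPh3, HCO2Na, DMF, 80 °C; 6-exo-trig carbopalladation of the enoate, formate reduction of the C11 palladium enolate) should close ring B to the 8(17)-exocyclic alkene ester F5 with the C11 arm equatorial. Epoxidation (mCPBA, NaHCO3, CH2Cl2, 0 °C) from the face away from the C10 methyl should give the 8,17-epoxide ester F6 with oxygen equatorial. LiAlH4 in THF then opens the epoxide at C17 and reduces the ester, and the route is rejoined at diol 15.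

Step 16. The organocopper species may attack the acyl carbon of the β-lactone or deprotonate it (elimination to crotonate) instead of displacing at the secondary β-carbon. The fallback replaces the SN2 opening by an auxiliary-controlled conjugate addition. It sets out from 18, converted to Grignard reagent 20 as before. The acceptor (S)-3-[(E)-but-2-enoyl]-4-phenyloxazolidin-2-one F7 is made from (S)-4-phenyloxazolidin-2-one, n-BuLi and (E)-crotonyl chloride. Addition of 20 with CuBr·SMe2 (THF–Me2S, −40 °C) to the chelated s-cis imide, anti to the phenyl group, should give the (13S) N-acyl oxazolidinone adduct F8. Cleavage with LiOH and H2O2 (THF–H2O, 0 °C) returns the auxiliary, and the route is rejoined at acid 21.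

**Further compounds**

F1 | step 2 | methyl 12-acetyldehydroabietate | CC(C)C1=CC2=C(C=C1C(C)=O)[C@]3(CCC[C@@]([C@@H]3CC2)(C)C(=O)OC)C
F2 | step 2 | methyl 12-acetoxydehydroabietate | CC(C)C1=CC2=C(C=C1OC(C)=O)[C@]3(CCC[C@@]([C@@H]3CC2)(C)C(=O)OC)C
F3 | step 2 | methyl 12-hydroxydehydroabietate | CC(C)C1=CC2=C(C=C1O)[C@]3(CCC[C@@]([C@@H]3CC2)(C)C(=O)OC)C
F4 | step 11 | C8 terminal enol triflate of keto-enoate 12 | CC(C)(C)[Si](C)(C)OC[C@@]1(C)CCC[C@](/C=C/C(=O)OCC)(C)[C@@H]1CCC(=C)OS(=O)(=O)C(F)(F)F
F5 | step 11 | ring-closed 8(17)-exocyclic alkene ethyl ester (C11 arm equatorial) | CC(C)(C)[Si](C)(C)OC[C@@]1(C)CCC[C@]2(C)[C@@H]1CCC(=C)[C@H]2CC(=O)OCC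
F6 | step 11 | 8,17-epoxide ethyl ester (epoxide oxygen equatorial, trans to the C11 arm) | CC(C)(C)[Si](C)(C)OC[C@@]1(C)CCC[C@]2(C)[C@@H]1CC[C@]3(OC3)[C@H]2CC(=O)OCC
F7 | step 16 | (S)-3-[(E)-but-2-enoyl]-4-phenyloxazolidin-2-one | C/C=C/C(=O)N1[C@@H](c2ccccc2)COC1=O
F8 | step 16 | (13S) N-acyl oxazolidinone conjugate adduct (8-OTES, 18-OTBS) | CC(C)(C)[Si](C)(C)OC[C@@]1(C)CCC[C@]2(C)[C@@H]1CC[C@](C)(O[Si](CC)(CC)CC)[C@H]2CC[C@H](C)CC(=O)N3[C@@H](c4ccccc4)COC3=O
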